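**Retrosynthetic overview**
1. The strategy rests on the only stereocentre, C3 of the 3-hydroxy-3-methylglutarate chain. It is a tertiary carbinol carbon bearing CH3, OH and two CH2C(=O) arms, and it is chiral only because one arm ends in the Z-sinapyl ester and the other in CO2H. The acid part therefore maps onto a prochiral six-membered cyclic anhydride (ring O1, C2(=O), C3H2, C4(CH3)(OH), C5H2, C6(=O)) whose carbonyl carbons C2 and C6 are enantiotopic.
2. Last disconnection: the ester C–O bond between the allylic oxygen and the pro-R carbonyl, giving unprotected (Z)-sinapyl alcohol and 3-hydroxy-3-methylglutaric anhydride. A lipase joins them, sets C3 and releases the free acid in one operation.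
3. (Z)-Sinapyl alcohol comes from a Z-cinnamate by hydride reduction, and the Z-cinnamate from Still–Gennari olefination of O-acetylsyringaldehyde. The anhydride comes from the commercial diacid by carbodiimide dehydration.
4. Ring order: the benzene ring is bought. The only ring built is the anhydride ring, made separately as a temporary symmetric device and opened again in the final step.

Key step: step 5

Assumption: the lipase is taken to acylate its serine with the pro-R carbonyl of the anhydride, the arm that pig-liver-type esterases are reported to hydrolyse in the dimethyl ester of the diacid. Sense and level of selectivity are to be confirmed by chiral HPLC on the first run. A lipase of better preference from a short panel (Burkholderia cepacia, Pseudomonas fluorescens, Rhizomucor miehei, porcine pancreas) would replace it without changing the route.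

**Step 1**
Reactants: 1 syringaldehyde (4-hydroxy-3,5-dimethoxybenzaldehyde)
Product: 2 4-acetoxy-3,5-dimethoxybenzaldehyde (4-O-acetylsyringaldehyde)
Conditions: Ac2O, pyridine, cat. DMAP, CH2Cl2, 0 °C to rt
Reagents that add atoms: acetic anhydride, CC(=O)OC(C)=O
Why: DMAP-catalysed O-acetylation of the phenol masks the acidic proton, so the aldehyde stays electrophilic and does not consume the base of step 2; the acetate is chosen because the hydride of step 3 removes it in passing.

**Step 2**
Reactants: 2 4-acetoxy-3,5-dimethoxybenzaldehyde; 3 methyl bis(2,2,2-trifluoroethyl)phosphonoacetate
Product: 5 methyl (Z)-3-(4-acetoxy-3,5-dimethoxyphenyl)prop-2-enoate, via potassium phosphonoacetate carbanion 4 (not isolated)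
Conditions: 3, KN(SiMe3)2, 18-crown-6, THF, −78 °C; then 2, −78 °C; sat. aq. NH4Cl at −78 °C; chromatography to remove the minor E ester
Reagents that add atoms: none
Why: Still–Gennari variant of the Horner–Wadsworth–Emmons olefination: with the electron-poor bis(trifluoroethyl) phosphonate and a crown-separated potassium counter-ion the first-formed syn adduct should eliminate faster than it reverts, so the alkene geometry is set kinetically as Z, while the stabilised carbanion should leave the hindered aryl acetate alone at −78 °C.

**Step 3**
Reactants: 5 methyl (Z)-3-(4-acetoxy-3,5-dimethoxyphenyl)prop-2-enoate
Product: 6 (Z)-sinapyl alcohol [4-((1Z)-3-hydroxyprop-1-enyl)-2,6-dimethoxyphenol]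
Conditions: i-Bu2AlH (5 equiv), CH2Cl2, −78 to −40 °C, light excluded; aq. KNaC4H4O6 (potassium sodium tartrate); quick chromatography on neutral silica; stored cold under argon in the dark
Reagents that add atoms: none
Why: Aluminium hydride 1,2-reduction of the enoate to the allylic alcohol (no conjugate reduction, geometry retained at low temperature) with concurrent reductive cleavage of the aryl acetate to the aluminium phenoxide and ethanol; the neutral tartrate work-up spares the acid- and light-sensitive para-hydroxycinnamyl alcohol.

**Step 4**
Reactants: 7 3-hydroxy-3-methylglutaric acid
Product: 8 3-hydroxy-3-methylglutaric anhydride (4-hydroxy-4-methyloxane-2,6-dione)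
Conditions: DCC (0.98 equiv), dry acetone, 0 °C to rt; urea filtered off; concentrated and crystallised from Et2O–hexane under exclusion of moisture
Reagents that add atoms: none
Why: Carbodiimide cyclodehydration: one carboxyl is activated as the O-acylisourea and the second closes the six-membered anhydride by intramolecular acyl substitution faster than the hindered tertiary hydroxyl can react; the neutral, base-free medium avoids β-elimination, and the slight deficit of carbodiimide ensures none reaches step 5.

**Step 5**
Reactants: 6 (Z)-sinapyl alcohol; 8 3-hydroxy-3-methylglutaric anhydride (1.5 equiv)
Product: 9 (3R)-3-hydroxy-5-[(2Z)-3-(4-hydroxy-3,5-dimethoxyphenyl)prop-2-enyloxy]-3-methyl-5-oxopentanoic acid (target)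
Conditions: immobilised Candida antarctica lipase B (Novozym 435), dry MTBE, 25 °C, argon, dark; enzyme filtered off; cold aq. NaHCO3 extraction, citric acid to pH 4, EtOAc
Reagents that add atoms: none
Why: The nucleophilic serine of the lipase attacks one of the two enantiotopic carbonyl carbons of 8, the anhydride ring opens to an acyl-enzyme that carries the other arm as a free carboxylic acid, and the primary allylic hydroxyl of 6 then takes over the acyl group, so the new ester C–O bond joins the allylic oxygen of 6 to the pro-R arm and the pro-S arm is released as the acid. The closest known reaction type is the lipase-catalysed desymmetrising alcoholysis of prochiral 3-substituted glutaric anhydrides, with the esterase half-hydrolysis of dialkyl 3-hydroxy-3-methylglutarates as the nearest case on this carbon skeleton; here it is applied to the 3-hydroxy-3-methyl anhydride and to a phenolic Z-allylic alcohol, an extension that has not been tested. No ring is closed: the six-membered anhydride ring is opened and nothing cyclic is formed. The new stereocentre C3 should become (R) under catalyst control alone, because the enzyme pocket must tell the hydroxyl from the methyl group on the carbinol carbon when it picks the carbonyl, and this choice is made at acyl-enzyme formation, before the large alcohol enters. The step needs pro-R over pro-S carbonyl selection, acylation of the primary allylic hydroxyl in preference to the phenol (shielded by its two ortho methoxy groups) and the tertiary hydroxyl (both poor lipase nucleophiles), and a slow uncatalysed background opening, which the base-free ethereal medium at ambient temperature should provide. The same neutral conditions should leave the Z alkene and the para-hydroxycinnamyl ester untouched and end the synthesis with no protecting group to remove.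

**Compound list**
1 | syringaldehyde (4-hydroxy-3,5-dimethoxybenzaldehyde) | COc1cc(C=O)cc(OC)c1O | starting material
2 | 4-acetoxy-3,5-dimethoxybenzaldehyde | COc1cc(C=O)cc(OC)c1OC(C)=O | intermediate
3 | methyl bis(2,2,2-trifluoroethyl)phosphonoacetate | COC(=O)CP(=O)(OCC(F)(F)F)OCC(F)(F)F | starting material
4 | potassium carbanion of methyl bis(2,2,2-trifluoroethyl)phosphonoacetate (formed in the flask) | COC(=O)[CH-]P(=O)(OCC(F)(F)F)OCC(F)(F)F.[K+] | intermediate
5 | methyl (Z)-3-(4-acetoxy-3,5-dimethoxyphenyl)prop-2-enoate | COc1cc(/C=C\C(=O)OC)cc(OC)c1OC(C)=O | intermediate
6 | (Z)-sinapyl alcohol | COc1cc(/C=C\CO)cc(OC)c1O | intermediate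
7 | 3-hydroxy-3-methylglutaric acid | CC(O)(CC(=O)O)CC(=O)O | starting material
8 | 3-hydroxy-3-methylglutaric anhydride | CC1(O)CC(=O)OC(=O)C1 | intermediate
9 | (R)-mono-(Z)-sinapyl 3-hydroxy-3-methylglutarate | COc1cc(/C=C\COC(=O)C[C@](C)(O)CC(=O)O)cc(OC)c1O | target

**Step count**
Total step count: 5.
Longest linear sequence: 4 steps (steps 1, 2, 3 and 5); step 4 is a one-step side branch.

**Steps most likely to fail**

Step 5. The enzyme may discriminate poorly between the two enantiotopic carbonyls or prefer the wrong one. The quaternary carbinol may slow acyl-enzyme formation so much that the racemic uncatalysed opening competes, or transfer of the acyl group to the large alcohol may be sluggish. The fallback sets out from 6 and 8 and returns at 9, and gives up the enzyme as the source of chirality. Anhydride 8 is opened by 6 in pyridine–CH2Cl2 at 0 °C to rt, the customary way of attaching a 3-hydroxy-3-methylglutaryl unit to a primary alcohol, to give racemic mono-(Z)-sinapyl 3-hydroxy-3-methylglutarate F1. The (R)-enantiomer 9 is then isolated by preparative chromatography on an immobilised polysaccharide chiral stationary phase (supercritical CO2–methanol). The same separation would polish material of incomplete enantiopurity from step 5.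

Step 2. The kinetic Z preference may erode through reversible addition to the electron-rich aldehyde, or the acetyl group may transfer from the aryl acetate to the carbanion. The fallback sets out from 2 and returns at 5, and no longer sets the geometry in the olefination. A Wittig reaction of 2 with methyl (triphenylphosphoranylidene)acetate in toluene gives methyl (E)-3-(4-acetoxy-3,5-dimethoxyphenyl)prop-2-enoate F2. This is isomerised by triplet energy transfer (fac-Ir(ppy)3, blue light, MeCN, rt) to a Z-enriched photostationary mixture, from which 5 is separated on silica while recovered F2 is irradiated again.

Step 3. The reductive loss of the acetate alongside the ester reduction may be incomplete or untidy. Partial Z to E isomerisation on the Lewis-acidic aluminium species is possible, as is decomposition of the air-, acid- and light-sensitive product during work-up. The fallback sets out from 5 and returns at 6, and separates the two events. Pyrrolidine in CH2Cl2 at 0 °C selectively aminolyses the phenolic acetate to give methyl (Z)-sinapate F3. i-Bu2AlH in toluene (−78 to 0 °C) then reduces the ester of the aluminium phenoxide formed in the flask, the established way to monolignols from hydroxycinnamate esters, to give 6.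

**Further compounds**
F1 | step 5 | racemic mono-(Z)-sinapyl 3-hydroxy-3-methylglutarate | COc1cc(/C=C\COC(=O)CC(C)(O)CC(=O)O)cc(OC)c1O
F2 | step 2 | methyl (E)-3-(4-acetoxy-3,5-dimethoxyphenyl)prop-2-enoate | COc1cc(/C=C/C(=O)OC)cc(OC)c1OC(C)=O
F3 | step 3 | methyl (Z)-sinapate | COc1cc(/C=C\C(=O)OC)cc(OC)c1O
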